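- I began at the late end of the run in epsilon. Suppose the 0.800 equiv of partner, the limiting reagent, has been used up; the scheme then leaves first product one exit, the reaction with starting material that gives side product. That exit is pseudo-first-order, so the quantity to carry is a drain constant d, and exp(−d·t) is the fraction of first product that survives a time t.

| flask | starting material | partner | temperature | time |
|---|---|---|---|---|
| epsilon | 0.050 M | 0.800 equiv | 110 °C | 8.0 min |
| theta | 0.050 M | 0.800 equiv | 60 °C | 8.0 min |
| alpha | 0.050 M | 0.800 equiv | 85 °C | 8.0 min |

    starting material + partner → first product + by-product (k1 = 1.24 M⁻¹ min⁻¹, Ea1 = 47.0 kJ mol⁻¹)
    starting material + partner → other mono adduct + by-product (k2 = 1.72 M⁻¹ min⁻¹, Ea2 = 61.0 kJ mol⁻¹)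
    partner + first product → bis adduct + by-product (k3 = 0.585 M⁻¹ min⁻¹, Ea3 = 71.0 kJ mol⁻¹)
    partner + other mono adduct → bis adduct + by-product (k4 = 2.20 M⁻¹ min⁻¹, Ea4 = 49.0 kJ mol⁻¹)
    starting material + by-product ⇌ idle adduct, settled at all times (K5 = 29.9 M⁻¹, ΔH5 = −50.0 kJ mol⁻¹)
    starting material + first product → side product (k6 = 0.468 M⁻¹ min⁻¹, Ea6 = 77.0 kJ mol⁻¹)
    (constants at 60 °C)

- the flask that comes out highest in amount of first product, in percent of the starting material charged, or "all alike" when all lie within 1.5 percentage points (epsilon / theta / alpha / all alike)
- first product at the end, in percent of the starting material charged, epsilon
- first product at the end, in percent of the starting material charged, theta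
- first product at the end, in percent of the starting material charged, alpha

- percentages count the starting material that a species holds: one side product counts as two
- by-product is meant together with its idle adduct
- all constants are for 60 °C and move with temperature by the activation energies and enthalpies

- In epsilon the Arrhenius factor lifts the side-step constant to 17.6 M⁻¹ min⁻¹, so I needed the leftover fraction X of starting material. My first guess was one partner per starting material, X = 20.0 %.
- I doubted that at once, since partner added to other mono adduct costs no starting material. At the temperature of epsilon a share s = 0.728 of the addition to starting material gives other mono adduct, and that adduct takes partner with r = 0.529 of the combined constant.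
- Integrating these two rates gives the other mono adduct standing at any X, and whatever was made beyond that has gone on to bis adduct. Putting my guess back in raised X for epsilon to 43.2 %, and going round once more gave 29.0 %. The answers bracket the solution, so I took their mean, 36.1 %.
- That mean ignored the side step, which itself eats starting material. I put the first product made in epsilon at about 17.4 % of the charge. The side step competes for it against the second addition, and with both charges at full strength it takes a share of 0.570; assuming that starting share for the whole run brought my X down to 26.2 %.
- Part of that is also bound as idle adduct. The equilibrium constant falls to 2.84 M⁻¹ in epsilon and by-product reaches about 0.0400 M, so free starting material is 23.5 %. The drain constant, side-step constant times free starting material, came to 0.207 min⁻¹.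
- Applied over the whole 8.0 min, this gave me an estimate of 3.31 % of first product in epsilon. I objected that second addition also removes some, so I expected this estimate to sit high.
- For theta I made a rough estimate, not a bound: the cold share of first product, equal-charge second-order conversion, and d with the whole charge free gave 18.8 %. I expected idle adduct to pull that down, yet it stood well above my epsilon estimate, so I chose theta and placed alpha between them without reckoning it.
- The forecast named theta, with 2 % for epsilon, 14.2 % for theta and 10.6 % for alpha. Its ground for epsilon was that “leftover starting material consumes it”. My epsilon figure lay above its figure.
- The simulation gave theta, with 2.28 % in epsilon, 14.6 % in theta and 11.6 % in alpha. Striking out the side step, the largest single effect, lifts epsilon from 2.28 % to 13.5 %. Applied to the 5.10 % standing in epsilon at 4.00 min, with partner at 0.956 % of its charge, my d predicts 2.23 % at 8.00 min, and the reading is 2.28 %. In alpha, the mean of its starting-material readings gives d = 0.0352 min⁻¹, which, carried on from 8.00 min, takes 11.6 % down to 0.920 %, against the reading of 1.34 % at 80.0 min.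

The constants used here belong to no real substance; the run is a simulation.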